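The earlier runs and the new flask are calculated on assumed constants; noise was put on by code.

I read each run at one early time, where product stands between 15.2 % and 21.6 %, around the 20 % conversion asked about.

| setting | teal | amber | grey | flask |
|---|---|---|---|---|
| starting material | 10 mM | 10 mM | 15 mM | 10 mM |
| coupling partner | 1 equiv | 1 equiv | 1 equiv | 1.00 equiv |
| free catalyst | 8.7 mol% | 14 mol% | 6.2 mol% | 6.2 mol% |
| added ligand | 0.85 mM | 0.85 mM | 0.85 mM | 0.85 mM |
| remark | run made earlier | run made earlier | run made earlier |  |

| run | time / h | product / % |
|---|---|---|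
| teal | 0.250 | 6.4 |
| teal | 0.417 | 11.4 |
| teal | 0.667 | 18.5 |
| teal | 1.33 | 33.9 |
| teal | 2.00 | 46.1 |
| teal | 3.00 | 60.2 |
| amber | 0.500 | 21.6 |
| amber | 1.00 | 39.3 |
| amber | 1.50 | 52.8 |
| amber | 2.00 | 62.0 |
| amber | 2.50 | 69.5 |
| amber | 3.00 | 75.5 |
| grey | 0.250 | 8.1 |
| grey | 0.500 | 15.2 |
| grey | 0.833 | 24.7 |
| grey | 1.50 | 38.9 |
| grey | 3.00 | 61.3 |

(scatter of a reading: 0.3 percentage points)

1. factor on the rate of making product when 20 % of the starting material are converted if free catalyst is charged twice over
2. factor on the rate when 20 % of the starting material are converted if free catalyst is charged at 1.2 mol% instead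



From such a reading I take the first-order constant, the logarithm of what was charged over what remains, divided by the time, counting product as what was converted. Dividing that by the catalyst charged gives the specific rate, the first-order constant per millimolar of catalyst charged. The table reads:

- teal, 0.667 h: catalyst 0.870 mM, constant 0.307 h⁻¹, specific rate 0.353 mM⁻¹ h⁻¹
- amber, 0.500 h: catalyst 1.40 mM, constant 0.487 h⁻¹, specific rate 0.348 mM⁻¹ h⁻¹
- grey, 0.500 h: catalyst 0.930 mM, constant 0.330 h⁻¹, specific rate 0.355 mM⁻¹ h⁻¹

The last column barely moves, although grey starts at 15 mM, so I carry the mean, 0.352 mM⁻¹ h⁻¹. Reading amber against teal tests the small term: if added ligand removed catalyst mole for mole, amber would outrun teal by 27.5, but the readings give 1.59, close to the ratio of the charges, 1.61. At fixed conversion the rate is then the specific rate times catalyst times what remains, so I commit to a factor of 2 on doubling and 0.194 at 1.2 mol%. The flask's catalyst charge of 0.620 mM lies below the ligand's 0.85 mM, outside the catalyst range I read.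

The forecast gives 2 and 0.19, saying “The rate is therefore linear in catalyst through the origin”.

The simulation gives 2.04 and 0.189.

    coupling partner + free catalyst → catalyst intermediate A (k = 15.0 M⁻¹ min⁻¹)
    starting material + catalyst intermediate A → catalyst intermediate B (k = 21.0 M⁻¹ min⁻¹)
    catalyst intermediate B ⇌ free catalyst + product (K = 0.0270 M, k = 5.80 min⁻¹)
    free catalyst + added ligand ⇌ idle complex (K = 840 M⁻¹, k = 360 M⁻¹ min⁻¹)

For the flask, the specific rate gives a constant of 0.218 h⁻¹, hence 35.3 % product after 2.00 h, and the flask holds 35.8 %. For the flask charged at 1.2 mol%, the same specific rate gives a constant of 0.0422 h⁻¹, and the simulated factor stands at 0.189. At 1.49 h in the flask, coupling partner uses free catalyst at 0.42 of the rate at which added ligand does in its forward step, slower. After 2.00 h the catalyst charged to the flask stands as free catalyst 41.1 %, catalyst intermediate A 28.6 %, catalyst intermediate B 6.11 % and off-cycle idle complex 24.2 %.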